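The cyclohexene is numbered C1 (quaternary, carrying methyl and the styryl carbon Cα), C2, C3, C4(Me)=C5 and C6 (carrying H and coumarin B). Since Cα hangs on C1 and the olefinic ring carbon C5 is bonded to C6, only the C1–C6 bond separates them, and tying Cα to C5 gives a cyclobutene (Cα, C1, C6, C5) on which both stereocentres are set. Ruthenium-catalysed ring-rearrangement metathesis of that cyclobutene, whose C1 also bears a 3-methylbut-3-enyl chain cis to the C6 aryl group, cleaves Cα=C5, closes the six-membered ring at C4=C5 and releases Cα as a vinyl group in one operation. Coumarin B is then annulated and coumarin A attached by a Heck reaction.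

Key step: step 11

Assumption: the sense of induction in step 6 is written for the DTBM-SEGPHOS enantiomer that delivers the drawn configuration; a first run shows which one that is.

Step 1
Reactants: 1 4-bromo-3-methoxyphenol
Product: 2 (4-bromo-3-methoxyphenoxy)triisopropylsilane
Conditions: i-Pr3SiCl (1.1 equiv), imidazole (2 equiv), DMF, rt
Reagents that add atoms: chlorotriisopropylsilane, CC(C)[Si](Cl)(C(C)C)C(C)C
Why: Silylation of the phenol with the bulky chlorosilane and imidazole gives an aryl silyl ether that should withstand zinc chloride, organolithium reagents and amine bases in the following steps and that leaves with fluoride.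

Step 2
Reactants: 3 hex-5-yn-2-one
Product: 4 2-(but-3-yn-1-yl)-2-methyl-1,3-dioxolane
Conditions: HOCH2CH2OH (1.5 equiv), p-TsOH·H2O (2 mol %), benzene, reflux, Dean–Stark trap
Reagents that add atoms: ethylene glycol, OCCO
Why: Acid-catalysed ketalisation with azeotropic removal of water masks the methyl ketone, which would otherwise interfere with the hydride, enolate and hydrazone chemistry of steps 6 to 8.

Step 3
Reactants: 2 (4-bromo-3-methoxyphenoxy)triisopropylsilane; 4 2-(but-3-yn-1-yl)-2-methyl-1,3-dioxolane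
Product: 5 {3-methoxy-4-[4-(2-methyl-1,3-dioxolan-2-yl)but-1-yn-1-yl]phenoxy}triisopropylsilane
Conditions: Pd(PhCN)2Cl2 (3 mol %), P(t-Bu)3·HBF4 (6 mol %), CuI (2 mol %), i-Pr2NH, dioxane, rt
Reagents that add atoms: none
Why: Sonogashira coupling, in which the bulky electron-rich phosphine lets the electron-rich aryl bromide add oxidatively to zerovalent palladium at room temperature and the copper acetylide of 4 then transmetalates, while silyl ether and ketal are inert to the amine base.

Step 4
Reactants: 5 {3-methoxy-4-[4-(2-methyl-1,3-dioxolan-2-yl)but-1-yn-1-yl]phenoxy}triisopropylsilane; 6 trichloroacetyl chloride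
Product: 8 4,4-dichloro-3-[2-methoxy-4-(triisopropylsilyloxy)phenyl]-2-[2-(2-methyl-1,3-dioxolan-2-yl)ethyl]cyclobut-2-en-1-one, via dichloroketene 7 (not isolated)
Conditions: Zn–Cu couple (3 equiv), Et2O/DME (5:1), rt, slow addition of 6; crude product used directly
Reagents that add atoms: none
Why: Ketene–alkyne [2+2] cycloaddition in which dichloroketene, formed by zinc dechlorination of 6, bonds through its carbonyl carbon to the alkyne carbon remote from the arene because the developing positive charge is best carried by the aryl-bearing carbon, so the carbonyl ends up next to the alkyl-substituted carbon, and dimethoxyethane ties up zinc chloride so that the ketal is kept.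

Step 5
Reactants: 8 4,4-dichloro-3-[2-methoxy-4-(triisopropylsilyloxy)phenyl]-2-[2-(2-methyl-1,3-dioxolan-2-yl)ethyl]cyclobut-2-en-1-one
Product: 9 3-[2-methoxy-4-(triisopropylsilyloxy)phenyl]-2-[2-(2-methyl-1,3-dioxolan-2-yl)ethyl]cyclobut-2-en-1-one
Conditions: Zn dust (4 equiv), AcOH, TMEDA, EtOH, 0 °C → rt
Reagents that add atoms: none
Why: Reductive dehalogenation of an alpha,alpha-dichloro ketone, in which zinc removes the two chlorines one after the other through zinc enolates that the amine-buffered acetic acid protonates, under conditions too mild for the enone, the ketal or the silyl ether.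

Step 6
Reactants: 9 3-[2-methoxy-4-(triisopropylsilyloxy)phenyl]-2-[2-(2-methyl-1,3-dioxolan-2-yl)ethyl]cyclobut-2-en-1-one
Product: 12 (2S,3R)-3-[2-methoxy-4-(triisopropylsilyloxy)phenyl]-2-methyl-2-[2-(2-methyl-1,3-dioxolan-2-yl)ethyl]cyclobutan-1-one, via silyl enol ether 10 (not isolated), via lithium enolate 11 (not isolated)
Conditions: Cu(OAc)2 (5 mol %), DTBM-SEGPHOS (5.5 mol %, whichever enantiomer gives 12), Ph2SiH2 (0.55 equiv), toluene, 0 °C; then MeLi (1.0 equiv), THF, −78 → 0 °C; then MeI (3 equiv), DMPU, −78 → −20 °C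
Reagents that add atoms: iodomethane, CI
Why: Copper hydride-catalysed asymmetric conjugate reduction of the strained beta-aryl enone places hydride on the aryl-bearing carbon under control of the chiral bisphosphine and gives the regiodefined silyl enol ether, which methyllithium cleaves to the lithium enolate (regiospecific enolate generation) that iodomethane alkylates on the face away from the neighbouring aryl group, so the quaternary centre is set by the first one with methyl trans to aryl.

Step 7
Reactants: 12 (2S,3R)-3-[2-methoxy-4-(triisopropylsilyloxy)phenyl]-2-methyl-2-[2-(2-methyl-1,3-dioxolan-2-yl)ethyl]cyclobutan-1-one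
Product: 13 N'-[(1E,2S,3S)-3-[2-methoxy-4-(triisopropylsilyloxy)phenyl]-2-methyl-2-[2-(2-methyl-1,3-dioxolan-2-yl)ethyl]cyclobutylidene]-2,4,6-triisopropylbenzenesulfonohydrazide
Conditions: 2,4,6-(i-Pr)3C6H2SO2NHNH2 (1.1 equiv), THF, 4 Å molecular sieves, rt
Reagents that add atoms: 2,4,6-triisopropylbenzenesulfonyl hydrazide, CC(C)c1cc(C(C)C)c(S(=O)(=O)NN)c(C(C)C)c1
Why: Condensation of the strained, electrophilic cyclobutanone with the arenesulfonyl hydrazide gives the hydrazone with the sulfonamide nitrogen turned away from the quaternary carbon, and no acid is added so that the ketal is kept.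

Step 8
Reactants: 13 N'-[(1E,2S,3S)-3-[2-methoxy-4-(triisopropylsilyloxy)phenyl]-2-methyl-2-[2-(2-methyl-1,3-dioxolan-2-yl)ethyl]cyclobutylidene]-2,4,6-triisopropylbenzenesulfonohydrazide
Product: 15 2-{2-[(1R,4S)-4-[2-methoxy-4-(triisopropylsilyloxy)phenyl]-1-methylcyclobut-2-en-1-yl]ethyl}-2-methyl-1,3-dioxolane, via cyclobutenyllithium 14 (not isolated)
Conditions: n-BuLi (2.2 equiv), THF, −78 → 0 °C; then H2O
Reagents that add atoms: none
Why: Shapiro reaction, in which butyllithium removes the N–H proton and a proton of the only alpha-methylene group, the dianion loses sulfinate and dinitrogen near 0 °C to give the cyclobutenyllithium, and water protonates it to the cyclobutene without touching either stereocentre.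

Step 9
Reactants: 15 2-{2-[(1R,4S)-4-[2-methoxy-4-(triisopropylsilyloxy)phenyl]-1-methylcyclobut-2-en-1-yl]ethyl}-2-methyl-1,3-dioxolane
Product: 17 4-[(1R,4S)-4-(4-hydroxy-2-methoxyphenyl)-1-methylcyclobut-2-en-1-yl]butan-2-one, via phenol ketal 16 (not isolated)
Conditions: TBAF (1.1 equiv), THF, 0 °C; then 1 M aq. HCl, rt
Reagents that add atoms: water, O
Why: Fluoride cleaves the Si–O bond of the aryl silyl ether and the aqueous acid added to the same flask hydrolyses the dioxolane (acetal hydrolysis), conditions under which the unactivated cyclobutene is not expected to be protonated.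

Step 10
Reactants: 17 4-[(1R,4S)-4-(4-hydroxy-2-methoxyphenyl)-1-methylcyclobut-2-en-1-yl]butan-2-one
Product: 18 3-methoxy-4-[(1S,4R)-4-methyl-4-(3-methylbut-3-en-1-yl)cyclobut-2-en-1-yl]phenol
Conditions: Ph3PCH3Br (3 equiv), KOt-Bu (2.9 equiv), THF, 0 °C → rt; aq. NH4Cl work-up
Reagents that add atoms: methyltriphenylphosphonium bromide, C[P+](c1ccccc1)(c1ccccc1)c1ccccc1.[Br-]
Why: Wittig methylenation of the methyl ketone, in which the first equivalent of ylide only deprotonates the phenol and the resulting phenoxide is a spectator that is reprotonated on work-up.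

Step 11
Reactants: 18 3-methoxy-4-[(1S,4R)-4-methyl-4-(3-methylbut-3-en-1-yl)cyclobut-2-en-1-yl]phenol
Product: 19 4-[(1S,6R)-6-ethenyl-3,6-dimethylcyclohex-2-en-1-yl]-3-methoxyphenol
Conditions: second-generation Hoveyda–Grubbs catalyst RuCl2(SIMes)(=CH-C6H4-2-Oi-Pr) (5 mol %), CH2Cl2 (0.005 M), 40 °C
Reagents that add atoms: none
Why: The ruthenium methylidene adds [2+2] across the strained Cα=C5 bond with the metal on C5, and cycloreversion opens the four-membered ring to a C5 alkylidene while Cα is released as the terminal vinyl carbon; this alkylidene then adds across the tethered C4=CH2 bond and a second cycloreversion forms C4=C5 and returns the methylidene. The closest known reaction type is the ring-opening/ring-closing (ring-rearrangement) metathesis of cyclobutenes that carry an alkenyl side chain. The one ring formed is the cyclohexene, closed by ring-closing metathesis of the C5 alkylidene onto the 1,1-disubstituted alkene through a ruthenacyclobutane, with release of ring strain paying for the hindered closure. No stereocentre is created, because C1 and C6 were fixed on the rigid four-membered ring and none of their bonds is broken. The step needs the metal on C5 and not on Cα (a Cα alkylidene would close to a cyclopentene), which the quaternary C1 next to Cα should secure, and it needs initiation at the ring and not at the chain, which the sluggish 1,1-disubstituted alkene ensures. High dilution holds back oligomerisation and the low temperature avoids thermal electrocyclic opening of the 3-arylcyclobutene.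

Step 12
Reactants: 19 4-[(1S,6R)-6-ethenyl-3,6-dimethylcyclohex-2-en-1-yl]-3-methoxyphenol
Product: 20 5-[(1S,6R)-6-ethenyl-3,6-dimethylcyclohex-2-en-1-yl]-2-hydroxy-4-methoxybenzaldehyde
Conditions: MgCl2 (2 equiv), Et3N (4 equiv), (CH2O)n (6 equiv), MeCN, 80 °C
Reagents that add atoms: paraformaldehyde (as formaldehyde), C=O
Why: Magnesium-mediated ortho-formylation of the phenol (Casnati–Skattebøl reaction), in which the magnesium phenoxide delivers formaldehyde to the free ortho position para to the methoxy group (the position between the two oxygens is crowded) and a second formaldehyde oxidises the benzylic alkoxide by hydride transfer, both alkenes being inert.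

Step 13
Reactants: 20 5-[(1S,6R)-6-ethenyl-3,6-dimethylcyclohex-2-en-1-yl]-2-hydroxy-4-methoxybenzaldehyde
Product: 22 6-[(1S,6R)-6-ethenyl-3,6-dimethylcyclohex-2-en-1-yl]-7-methoxy-2H-chromen-2-one, via aryl ester ylide 21 (not isolated)
Conditions: Ph3P=C=C=O (1.2 equiv), toluene, 110 °C
Reagents that add atoms: (triphenylphosphoranylidene)ketene, O=C=C=P(c1ccccc1)(c1ccccc1)c1ccccc1
Why: The phenol adds to the ketene carbon of the cumulated ylide to give an aryl (triphenylphosphoranylidene)acetate whose intramolecular Wittig reaction with the neighbouring aldehyde can only form the cis alkene of the lactone, so the coumarin should form under neutral conditions that both alkenes tolerate.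

Step 14
Reactants: 23 5-bromo-2-hydroxy-4-methoxybenzaldehyde
Product: 25 6-bromo-7-methoxy-2H-chromen-2-one, via aryl ester ylide 24 (not isolated)
Conditions: Ph3P=C=C=O (1.2 equiv), toluene, 110 °C
Reagents that add atoms: (triphenylphosphoranylidene)ketene, O=C=C=P(c1ccccc1)(c1ccccc1)c1ccccc1
Why: The same addition of the phenol to the cumulated ylide followed by intramolecular Wittig lactonisation builds the coumarin ring, and the aryl bromide is untouched.

Step 15
Reactants: 22 6-[(1S,6R)-6-ethenyl-3,6-dimethylcyclohex-2-en-1-yl]-7-methoxy-2H-chromen-2-one; 25 6-bromo-7-methoxy-2H-chromen-2-one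
Product: 26 6-[(1S,6R)-6-[(E)-2-(7-methoxy-2-oxo-2H-chromen-6-yl)ethenyl]-3,6-dimethylcyclohex-2-en-1-yl]-7-methoxy-2H-chromen-2-one
Conditions: Pd2(dba)3 (2.5 mol %), P(t-Bu)3·HBF4 (10 mol %), Cy2NMe (1.5 equiv), dioxane, 90 °C
Reagents that add atoms: none
Why: Heck reaction, in which the aryl bromide adds oxidatively to zerovalent palladium, the arylpalladium inserts into the vinyl group with the aryl group on the terminal carbon, and because quaternary C1 has no hydrogen the only beta-hydride elimination possible gives the E-styrene, which cannot migrate further, while the trisubstituted ring alkene and the coumarin double bonds are too hindered to compete.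

Compound list
1 | 4-bromo-3-methoxyphenol | COc1cc(O)ccc1Br | starting material
2 | (4-bromo-3-methoxyphenoxy)triisopropylsilane | COc1cc(O[Si](C(C)C)(C(C)C)C(C)C)ccc1Br | intermediate
3 | hex-5-yn-2-one | CC(=O)CCC#C | starting material
4 | 2-(but-3-yn-1-yl)-2-methyl-1,3-dioxolane | CC1(CCC#C)OCCO1 | intermediate
5 | {3-methoxy-4-[4-(2-methyl-1,3-dioxolan-2-yl)but-1-yn-1-yl]phenoxy}triisopropylsilane | COc1cc(O[Si](C(C)C)(C(C)C)C(C)C)ccc1C#CCCC2(C)OCCO2 | intermediate
6 | trichloroacetyl chloride | O=C(Cl)C(Cl)(Cl)Cl | starting material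
7 | dichloroketene | O=C=C(Cl)Cl | intermediate
8 | 4,4-dichloro-3-[2-methoxy-4-(triisopropylsilyloxy)phenyl]-2-[2-(2-methyl-1,3-dioxolan-2-yl)ethyl]cyclobut-2-en-1-one | O=C1C(CCC2(C)OCCO2)=C(c3ccc(O[Si](C(C)C)(C(C)C)C(C)C)cc3OC)C1(Cl)Cl | intermediate
9 | 3-[2-methoxy-4-(triisopropylsilyloxy)phenyl]-2-[2-(2-methyl-1,3-dioxolan-2-yl)ethyl]cyclobut-2-en-1-one | O=C1CC(c2ccc(O[Si](C(C)C)(C(C)C)C(C)C)cc2OC)=C1CCC3(C)OCCO3 | intermediate
10 | bis({(3S)-3-[2-methoxy-4-(triisopropylsilyloxy)phenyl]-2-[2-(2-methyl-1,3-dioxolan-2-yl)ethyl]cyclobut-1-en-1-yl}oxy)diphenylsilane | c1ccccc1[Si](c1ccccc1)(OC1=C(CCC2(C)OCCO2)[C@@H](c2ccc(O[Si](C(C)C)(C(C)C)C(C)C)cc2OC)C1)OC1=C(CCC2(C)OCCO2)[C@@H](c2ccc(O[Si](C(C)C)(C(C)C)C(C)C)cc2OC)C1 | intermediate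
11 | lithium (3S)-3-[2-methoxy-4-(triisopropylsilyloxy)phenyl]-2-[2-(2-methyl-1,3-dioxolan-2-yl)ethyl]cyclobut-1-en-1-olate | [Li]OC1=C(CCC2(C)OCCO2)[C@@H](c2ccc(O[Si](C(C)C)(C(C)C)C(C)C)cc2OC)C1 | intermediate
12 | (2S,3R)-3-[2-methoxy-4-(triisopropylsilyloxy)phenyl]-2-methyl-2-[2-(2-methyl-1,3-dioxolan-2-yl)ethyl]cyclobutan-1-one (methyl trans to aryl) | O=C1C[C@H](c2ccc(O[Si](C(C)C)(C(C)C)C(C)C)cc2OC)[C@]1(C)CCC3(C)OCCO3 | intermediate
13 | N'-[(1E,2S,3S)-3-[2-methoxy-4-(triisopropylsilyloxy)phenyl]-2-methyl-2-[2-(2-methyl-1,3-dioxolan-2-yl)ethyl]cyclobutylidene]-2,4,6-triisopropylbenzenesulfonohydrazide | CC(C)c1cc(C(C)C)c(S(=O)(=O)N/N=C2\C[C@H](c3ccc(O[Si](C(C)C)(C(C)C)C(C)C)cc3OC)[C@]2(C)CCC4(C)OCCO4)c(C(C)C)c1 | intermediate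
14 | {(3S,4S)-3-[2-methoxy-4-(triisopropylsilyloxy)phenyl]-4-methyl-4-[2-(2-methyl-1,3-dioxolan-2-yl)ethyl]cyclobut-1-en-1-yl}lithium | [Li]C1=C[C@H](c2ccc(O[Si](C(C)C)(C(C)C)C(C)C)cc2OC)[C@]1(C)CCC3(C)OCCO3 | intermediate
15 | 2-{2-[(1R,4S)-4-[2-methoxy-4-(triisopropylsilyloxy)phenyl]-1-methylcyclobut-2-en-1-yl]ethyl}-2-methyl-1,3-dioxolane | C1=C[C@H](c2ccc(O[Si](C(C)C)(C(C)C)C(C)C)cc2OC)[C@]1(C)CCC3(C)OCCO3 | intermediate
16 | 3-methoxy-4-[(1S,4R)-4-methyl-4-[2-(2-methyl-1,3-dioxolan-2-yl)ethyl]cyclobut-2-en-1-yl]phenol | C1=C[C@H](c2ccc(O)cc2OC)[C@]1(C)CCC3(C)OCCO3 | intermediate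
17 | 4-[(1R,4S)-4-(4-hydroxy-2-methoxyphenyl)-1-methylcyclobut-2-en-1-yl]butan-2-one | C1=C[C@H](c2ccc(O)cc2OC)[C@]1(C)CCC(C)=O | intermediate
18 | 3-methoxy-4-[(1S,4R)-4-methyl-4-(3-methylbut-3-en-1-yl)cyclobut-2-en-1-yl]phenol (aryl cis to the butenyl chain) | C1=C[C@H](c2ccc(O)cc2OC)[C@]1(C)CCC(C)=C | intermediate
19 | 4-[(1S,6R)-6-ethenyl-3,6-dimethylcyclohex-2-en-1-yl]-3-methoxyphenol | C=C[C@@]1(C)CCC(C)=C[C@@H]1c1ccc(O)cc1OC | intermediate
20 | 5-[(1S,6R)-6-ethenyl-3,6-dimethylcyclohex-2-en-1-yl]-2-hydroxy-4-methoxybenzaldehyde | C=C[C@@]1(C)CCC(C)=C[C@@H]1c1cc(C=O)c(O)cc1OC | intermediate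
21 | 4-[(1S,6R)-6-ethenyl-3,6-dimethylcyclohex-2-en-1-yl]-2-formyl-5-methoxyphenyl (triphenyl-λ5-phosphanylidene)acetate | C=C[C@@]1(C)CCC(C)=C[C@@H]1c1cc(C=O)c(OC(=O)C=P(c2ccccc2)(c2ccccc2)c2ccccc2)cc1OC | intermediate
22 | 6-[(1S,6R)-6-ethenyl-3,6-dimethylcyclohex-2-en-1-yl]-7-methoxy-2H-chromen-2-one | C=C[C@@]1(C)CCC(C)=C[C@@H]1c1cc2ccc(=O)oc2cc1OC | intermediate
23 | 5-bromo-2-hydroxy-4-methoxybenzaldehyde | COc1cc(O)c(C=O)cc1Br | starting material
24 | 4-bromo-2-formyl-5-methoxyphenyl (triphenyl-λ5-phosphanylidene)acetate | COc1cc(OC(=O)C=P(c2ccccc2)(c2ccccc2)c2ccccc2)c(C=O)cc1Br | intermediate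
25 | 6-bromo-7-methoxy-2H-chromen-2-one | COc1cc2oc(=O)ccc2cc1Br | intermediate
26 | 6-[(1S,6R)-6-[(E)-2-(7-methoxy-2-oxo-2H-chromen-6-yl)ethenyl]-3,6-dimethylcyclohex-2-en-1-yl]-7-methoxy-2H-chromen-2-one (CNP0415737.1) | COc1cc2oc(=O)ccc2cc1/C=C/[C@@]1(C)CCC(C)=C[C@@H]1c1cc2ccc(=O)oc2cc1OC | target

Total step count: 15. Longest linear sequence: 13 steps (steps 1, 3 to 13 and 15, from 1 to 26).

Steps most likely to fail

Step 11. The cyclobutene may open with the metal on Cα, which leads on to five-membered ring closure, or the ring-opened alkylidene may add further cyclobutene (oligomerisation) before it finds the hindered 1,1-disubstituted alkene. Fallback: setting out from 18, the two events are separated. Ethenolysis with the first-generation Grubbs catalyst RuCl2(=CHPh)(PCy3)2 under ethene (1 atm, CH2Cl2, rt) opens only the strained ring, so the direction of opening no longer matters, and should give the triene 3-methoxy-4-[(3S,4R)-4-ethenyl-4,7-dimethylocta-1,7-dien-3-yl]phenol F1. Ring-closing metathesis of F1 with RuCl2(SIMes)(=CH-C6H4-2-Oi-Pr) in CH2Cl2 at 40 °C, where the catalyst should load on the vinyl group at the tertiary carbon and not on the one at the quaternary carbon, closes C4=C5 with loss of ethene and comes back to the route at 19.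

Step 6. Hydride transfer from the bulky chiral copper hydride to the tetrasubstituted, strained enone may be slow, may go to the carbonyl group or may discriminate the faces poorly, and proton exchange between enolate and product may blur the methylation. Fallback: setting out from 9, the same reductive methylation with the small achiral copper hydride [(Ph3P)CuH]6 (Ph2SiH2, toluene, rt; then MeLi; then MeI) should give racemic material, that is 12 together with its mirror image (2R,3S)-3-[2-methoxy-4-(triisopropylsilyloxy)phenyl]-2-methyl-2-[2-(2-methyl-1,3-dioxolan-2-yl)ethyl]cyclobutan-1-one F2. F2 is removed by preparative chromatography on a chiral stationary phase (resolution in place of asymmetric catalysis), and the route continues from 12.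

Step 8. Dianion formation at the strained ring may be incomplete, or excess butyllithium may metalate the arene between its two oxygens and trigger silyl migration from oxygen to carbon. Fallback: setting out from 12, KN(SiMe3)2 and PhNTf2 (THF, −78 °C) convert the ketone through its only possible enolate into (3S,4S)-3-[2-methoxy-4-(triisopropylsilyloxy)phenyl]-4-methyl-4-[2-(2-methyl-1,3-dioxolan-2-yl)ethyl]cyclobut-1-en-1-yl trifluoromethanesulfonate F3. Palladium-catalysed formate reduction (Pd(OAc)2, PPh3, n-Bu3N, HCO2H, DMF, 50 °C) then replaces the triflate by hydrogen and comes back to the route at 15.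

Further compounds
F1 | step 11 | 3-methoxy-4-[(3S,4R)-4-ethenyl-4,7-dimethylocta-1,7-dien-3-yl]phenol | C=C[C@H](c1ccc(O)cc1OC)[C@@](C)(C=C)CCC(C)=C
F2 | step 6 | (2R,3S)-3-[2-methoxy-4-(triisopropylsilyloxy)phenyl]-2-methyl-2-[2-(2-methyl-1,3-dioxolan-2-yl)ethyl]cyclobutan-1-one | O=C1C[C@@H](c2ccc(O[Si](C(C)C)(C(C)C)C(C)C)cc2OC)[C@@]1(C)CCC3(C)OCCO3
F3 | step 8 | (3S,4S)-3-[2-methoxy-4-(triisopropylsilyloxy)phenyl]-4-methyl-4-[2-(2-methyl-1,3-dioxolan-2-yl)ethyl]cyclobut-1-en-1-yl trifluoromethanesulfonate | FC(F)(F)S(=O)(=O)OC1=C[C@H](c2ccc(O[Si](C(C)C)(C(C)C)C(C)C)cc2OC)[C@]1(C)CCC3(C)OCCO3
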